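**Structural features**

Wailupemycin H is built from two 4-hydroxy-2-pyrones, ring C and ring D, joined through a methylene group between their nucleophilic carbons C3' and C3''. Ring C hangs by C6' on C4 of an 8-hydroxy-1-tetralone (aromatic ring A, carbocycle B: C1 carbonyl, C2 methylene, C3 bearing OH and phenyl, C4 bearing H and ring C). Ring D hangs by C6'' on C1''' of a 2-phenylnaphthalene-4,5-diol (rings E and F). The only stereocentres are the neighbours C3 (R, tertiary benzylic carbinol) and C4 (S); the C3 hydroxyl and the pyrone on C4 are cis on ring B, phenyl and pyrone trans. The naphthalene half is the tetralone half minus one molecule of water (loss of the C3 hydroxyl with a C2 hydrogen, then enolization of C1 through C4–H), so ring B is one easy dehydration away from aromatization. The tetralone half is fragile for the same reason: base opens E1cB elimination through C2, retro-aldol cleavage of C2–C3 or C3–C4 and epimerization at C4, acid ionizes C3, and the methylene bridge can come apart by retro-Michael reaction. The real difficulty is to set C3 and C4 together, in the absolute sense, in a ring that must not yet carry the C1 ketone while strong reagents are in use, and then to join two almost identical pyrone nucleophiles to one carbon without statistical mixing. The key step exploits the fact that O–C3–C4–C6' of ring B, with oxygen and C6' cis, is the atom sequence of a cis-fused β-lactone in which C6' is the acyl carbon.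

**Logic of the disconnections**

23 from 22: only the two aryl O–Si bonds (O8 and O5''') are cut. The phenols stay masked until the end so that the only nucleophilic carbons present during the union are the pyrone C3 positions. The forward step must be a fluoride cleavage mild enough for the β-hydroxy ketone.

22 from 18 and 20 (through 21): the C3'–CH2 bond is cut. Only one pyrone (ring D) carries the one-carbon electrophile, so the two halves cannot mix statistically. The gain is two monomers of half the size. The demand is that 21 is released under near-neutral conditions and that the bridge, once formed, is not allowed to equilibrate.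

20 from 19, and 19 from 18: the C3''–CH2 bond is cut (Mannich reaction), and then rings E and F are traced back to rings A and B of 18 by adding water across C2–C3. The naphthalene half therefore needs no synthesis of its own; the dehydration that threatens the tetralone is used once, deliberately, on part of the material. The demand is only that 18 is made in quantity.

18 from 17, and 17 from 16: the C1 carbonyl is traced to a silyl-protected carbinol. With C1 at the alcohol level there is no 1,3-diketone, no E1cB path through C2 and no o-quinodimethane enolate through C4 while enolates and heat are used. The price is a temporary stereocentre at C1, which is turned into an asset (see 12 from 10). The forward steps must remove an alkyl silyl ether beside an aryl one and oxidize a benzylic alcohol beside a pyrone enol.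

16 from 14, and 14 from 12 and 13: ring C is cut at O1'–C2' (acylketene cyclization) and at C5'–C6' (acyl transfer). C6' becomes the carbonyl carbon of a strained lactone and the remaining four carbons of ring C come from 13. The gain is that ring C is assembled after the stereocentres, from the group that set them. The demand is that the tertiary alkoxide set free at C3 does not trigger retro-aldol cleavage.

12 from 10 (key disconnection): the C3–C4 bond and the lactone O–C(=O) bond are cut together. In one sentence: keto acid 10 is closed by a catalytic enantioselective aldol-lactonization to the cis-fused β-lactone 12. This closes ring B, sets C3 and C4 as a pair with the cis O/C6' relationship built into the four-membered ring, and leaves an open-chain arylacetic acid with a remote ketone. The demand is catalyst control of the enolate face, in concert with the C1 centre.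

10 from 8, and 8 from 6 and 7: the aryl–C4 bond is cut. This places the acetic acid arm last on the arene, after the aldehyde has been used, and reduces the arene to a bromide. The forward step must couple an ester enolate in the presence of an enolizable ketone.

6 from 5, 5 from 2 and 3, 2 from 1: the C1–C2 bond is cut (aldol), and the silyl groups are removed. All carbons of ring B except C4 then come from a benzaldehyde and an acetophenone enol ether. The demand is an enantioselective aldol addition to a hindered aldehyde that gives the 1S carbinol.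

**Other disconnections considered**

Alternative 1: the first idea is to cut both CH2–pyrone bonds back to formaldehyde and two monomers, the tetralone A2 and the naphthyl pyrone A3, and to make A2 by the biomimetic C2–C3 aldol closure of the open-chain ketone A1, which already carries ring C. The forward key step would be the intramolecular aldol addition of the methyl ketone of A1 to its benzoyl group. In A1, C4 is flanked by benzoyl, aryl and pyrone and is configurationally labile, so the closure would have to be a dynamic kinetic resolution with an aryl methyl ketone as donor and a hindered ketone as acceptor, for which no catalyst class can be relied on. The C1 ketone is also present from the start, so A2 would sit in the very medium that promotes its retro-aldol cleavage and its dehydration to A3. The three-component union of A2, A3 and formaldehyde would moreover be statistical. The chosen plan keeps C1 masked, sets C3/C4 in a rigid bicycle under catalyst control, and gives the electrophilic role to one pyrone only.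

Alternative 2: the hidden symmetry can be used directly by joining two molecules of A2 with formaldehyde to the C2-symmetric homodimer A4 and removing one molecule of water from one half. The forward key step would be a mono-dehydration of A4. The two tetralone units of A4 are insulated from each other by two pyrones and a methylene group, so both should react at the same rate. The step can then give at best a statistical mixture of A4, the target and the doubly aromatized product, with recycling. The chosen plan performs the same dehydration on the monomer, where it can be driven to completion, and only then joins the halves.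

Alternative 3: ring B can be cut at C1–C2 and C3–C4 by a photoenolization/Diels–Alder reaction. Irradiation of aldehyde A5 would give a hydroxy-o-quinodimethane that adds a two-carbon dienophile; the C1 carbinol would be oxidized later. The polarity of this diene puts its nucleophilic end at C4, so the acceptor-bearing carbon of the dienophile bonds to C1. With a 2-phenylacrylate the adduct would be A6, with phenyl on C2 and not on C3. A dienophile with phenyl and oxygen on the β-carbon would be a push–pull alkene of low reactivity. The C3 hydroxyl and the absolute configuration would remain unsolved, and more steps would follow than in the chosen plan.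

Key step: step 6

Assumption: the tetralone–pyrone and naphthalene–pyrone bonds are taken to rotate freely, so C3 and C4 are the only stereo-elements; locants C1–C8a are those of the tetralone of the target throughout.

**Route**

Step 1
Reactants: 1 2-bromo-6-hydroxybenzaldehyde
Product: 2 2-bromo-6-[(triisopropylsilyl)oxy]benzaldehyde
Conditions: TIPSCl, imidazole, DMF, 23 °C
Reagents that add atoms: chlorotriisopropylsilane (TIPSCl), CC(C)[Si](Cl)(C(C)C)C(C)C
Why: Silylation of the phenol; the aryl triisopropylsilyl ether should survive Lewis acids, zinc and lithium enolates and acidic fluoride, and is removed last by buffered fluoride.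

Step 2
Reactants: 2 2-bromo-6-[(triisopropylsilyl)oxy]benzaldehyde; 3 trimethyl[(1-phenylethenyl)oxy]silane
Product: 5 (3S)-3-{2-bromo-6-[(triisopropylsilyl)oxy]phenyl}-3-hydroxy-1-phenylpropan-1-one, via trimethylsilyl ether 4 (not isolated)
Conditions: N-tosyl-(R)-tryptophan-derived B-n-butyl-1,3,2-oxazaborolidin-5-one (20 mol %), EtCN, −78 °C; then 1 M HCl, THF, 0 °C
Reagents that add atoms: none
Why: Catalytic enantioselective Mukaiyama aldol addition; the boron-bound aldehyde is shielded on one face by the indole ring and the enol silane should add to the Si face to give the 3S carbinol (future C1), the catalyst enantiomer being chosen for this sense since both tryptophan enantiomers are available; acidic work-up cleaves silyl ether 4.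

Step 3
Reactants: 5 (3S)-3-{2-bromo-6-[(triisopropylsilyl)oxy]phenyl}-3-hydroxy-1-phenylpropan-1-one
Product: 6 (3S)-3-{2-bromo-6-[(triisopropylsilyl)oxy]phenyl}-1-phenyl-3-[(triethylsilyl)oxy]propan-1-one
Conditions: TESCl, imidazole, CH2Cl2, 0 °C
Reagents that add atoms: chlorotriethylsilane (TESCl), CC[Si](Cl)(CC)CC
Why: Silylation of the secondary alcohol blocks retro-aldol cleavage and later lactonization with the acid; a triethylsilyl ether is chosen because acidic fluoride removes it while the aryl triisopropylsilyl ether stays.

Step 4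
Reactants: 6 (3S)-3-{2-bromo-6-[(triisopropylsilyl)oxy]phenyl}-1-phenyl-3-[(triethylsilyl)oxy]propan-1-one; 7 (2-tert-butoxy-2-oxoethyl)zinc bromide (BrZnCH2CO2t-Bu)
Product: 8 tert-butyl 2-{2-[(1S)-3-oxo-3-phenyl-1-[(triethylsilyl)oxy]propyl]-3-[(triisopropylsilyl)oxy]phenyl}acetate
Conditions: Pd(dba)2 (5 mol %), P(t-Bu)3 (5 mol %), THF, 23 °C
Reagents that add atoms: none
Why: Palladium-catalysed α-arylation of a zinc ester enolate (Reformatsky reagent in a Negishi-type coupling): oxidative addition of zerovalent palladium into C–Br, transmetalation and reductive elimination; the nearly neutral zinc enolate should leave the enolizable ketone and the β-silyloxy group alone, and the catalysed coupling is expected to outpace Reformatsky addition to the ketone at room temperature.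

Step 5
Reactants: 8 tert-butyl 2-{2-[(1S)-3-oxo-3-phenyl-1-[(triethylsilyl)oxy]propyl]-3-[(triisopropylsilyl)oxy]phenyl}acetate
Product: 10 2-{2-[(1S)-3-oxo-3-phenyl-1-[(triethylsilyl)oxy]propyl]-3-[(triisopropylsilyl)oxy]phenyl}acetic acid, via trimethylsilyl ester 9 (not isolated)
Conditions: TMSOTf, 2,6-lutidine, CH2Cl2, 0 °C; then pH 7 phosphate buffer, THF
Reagents that add atoms: none
Why: Silyl triflate-mediated cleavage of the tert-butyl ester (O-silylation, loss of isobutene) followed by hydrolysis of the silyl ester; the aprotic, buffered conditions should spare both silyl ethers and the β-silyloxy ketone, which aqueous base or protic acid would endanger.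

Step 6
Reactants: 10 2-{2-[(1S)-3-oxo-3-phenyl-1-[(triethylsilyl)oxy]propyl]-3-[(triisopropylsilyl)oxy]phenyl}acetic acid
Product: 12 (1S,3R,4S)-3-hydroxy-3-phenyl-1-[(triethylsilyl)oxy]-8-[(triisopropylsilyl)oxy]-1,2,3,4-tetrahydronaphthalene-4-carboxylic acid 3,4-lactone (cis-fused tricyclic β-lactone), via mixed tosyl anhydride 11 (not isolated)
Conditions: TsCl (1.5 equiv), i-Pr2NEt (4 equiv), LiCl (1 equiv), (S)-HBTM (20 mol %), CH2Cl2, 23 °C, slow addition of 10
Reagents that add atoms: none
Why: Intramolecular nucleophile-catalysed aldol-lactonization of a keto acid, the closest known reaction type being the isothiourea-catalysed formation of carbocycle-fused β-lactones from keto acids. TsCl converts 10 into mixed anhydride 11, the amidine nitrogen of (S)-HBTM is acylated, and i-Pr2NEt removes the now acidic benzylic C4–H to give a Z ammonium enolate held coplanar with the catalyst by the 1,5 O···S contact. Ring B closes by a 6-(enolexo)-exo-trig aldol addition of C4 to the C3 ketone (activated by LiCl), and the tertiary alkoxide closes the β-lactone by 4-exo-trig attack on the acyl ammonium carbon, which releases the catalyst. C4 is controlled by the catalyst: the pseudoaxial phenyl group of (S)-HBTM shields one enolate face, and by the usual model C3 should bond to the face that gives 4S (the mirror-image catalyst is equally available). C3 is controlled by the bicyclic transition state: only a cis-fused β-lactone can form, so the ketone oxygen ends up syn to the acyl carbon, which is the cis C3–O/C4–C6' relationship of the target, with phenyl pseudoequatorial. The 1S silyloxy group should reinforce this (matched pair), because it sits pseudoaxial to avoid the peri C8 silyloxy group and thereby favours the half-chair that has the lactone oxygen on its own face and phenyl equatorial. The step needs enolization at C4 and not at C2, which the acyl ammonium activation secures, and it needs the aryl-substituted β-lactone to survive, so it is run at or below room temperature to avoid decarboxylation.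

Step 7
Reactants: 12 (1S,3R,4S)-3-hydroxy-3-phenyl-1-[(triethylsilyl)oxy]-8-[(triisopropylsilyl)oxy]-1,2,3,4-tetrahydronaphthalene-4-carboxylic acid 3,4-lactone; 13 2,2,6-trimethyl-4H-1,3-dioxin-4-one
Product: 14 6-{2-oxo-2-[(1S,3R,4S)-3-hydroxy-3-phenyl-1-(triethylsilyloxy)-8-(triisopropylsilyloxy)-1,2,3,4-tetrahydronaphthalen-4-yl]ethyl}-2,2-dimethyl-4H-1,3-dioxin-4-one
Conditions: 13 (3 equiv), LiN(SiMe3)2 (3 equiv), THF, −78 °C; then 12, −78 to −40 °C; AcOH, −78 °C
Reagents that add atoms: none
Why: Claisen-type acylation of the vinylogous lithium enolate of 13 at its exocyclic carbon by the strained β-lactone (acyl–oxygen cleavage), which turns the lactone carbonyl into C6' and frees the C3 alkoxide with C3 and C4 untouched; the product is at once deprotonated between its two carbonyl groups, which should protect C4 from enolization and the C3–C4 bond from retro-aldol cleavage until the cold acidic quench.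

Step 8
Reactants: 14 6-{2-oxo-2-[(1S,3R,4S)-3-hydroxy-3-phenyl-1-(triethylsilyloxy)-8-(triisopropylsilyloxy)-1,2,3,4-tetrahydronaphthalen-4-yl]ethyl}-2,2-dimethyl-4H-1,3-dioxin-4-one
Product: 16 4-hydroxy-6-[(1S,3R,4S)-3-hydroxy-3-phenyl-1-(triethylsilyloxy)-8-(triisopropylsilyloxy)-1,2,3,4-tetrahydronaphthalen-4-yl]-2H-pyran-2-one, via acylketene 15 (not isolated)
Conditions: toluene, 110 °C, 30 min
Reagents that add atoms: none
Why: Thermal retro-hetero-Diels–Alder loss of acetone gives acylketene 15, which is trapped by the enol oxygen of the C6' ketone in a six-membered closure and tautomerizes to the 4-hydroxy-2-pyrone (ring C); the conditions are neutral, so C3 and C4 should be unaffected, and C4 is no longer α to a ketone afterwards.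

Step 9
Reactants: 16 4-hydroxy-6-[(1S,3R,4S)-3-hydroxy-3-phenyl-1-(triethylsilyloxy)-8-(triisopropylsilyloxy)-1,2,3,4-tetrahydronaphthalen-4-yl]-2H-pyran-2-one
Product: 17 4-hydroxy-6-[(1S,3R,4S)-1,3-dihydroxy-3-phenyl-8-(triisopropylsilyloxy)-1,2,3,4-tetrahydronaphthalen-4-yl]-2H-pyran-2-one
Conditions: HF·pyridine, pyridine, THF, 0 °C
Reagents that add atoms: none
Why: Acidic fluoride cleaves the alkyl triethylsilyl ether much faster than the aryl triisopropylsilyl ether; buffering with pyridine should keep the tertiary benzylic C3 carbinol from ionizing.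

Step 10
Reactants: 17 4-hydroxy-6-[(1S,3R,4S)-1,3-dihydroxy-3-phenyl-8-(triisopropylsilyloxy)-1,2,3,4-tetrahydronaphthalen-4-yl]-2H-pyran-2-one
Product: 18 4-hydroxy-6-[(3R,4S)-3-hydroxy-1-oxo-3-phenyl-8-(triisopropylsilyloxy)-1,2,3,4-tetrahydronaphthalen-4-yl]-2H-pyran-2-one
Conditions: MnO2 (activated, 20 equiv), CH2Cl2, 23 °C
Reagents that add atoms: none
Why: Surface oxidation of a benzylic secondary alcohol by MnO2, which should leave the tertiary carbinol and the pyrone enol alone; the temporary C1 stereocentre is erased here and the C1 ketone appears only after all basic steps are over.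

Step 11
Reactants: 18 4-hydroxy-6-[(3R,4S)-3-hydroxy-1-oxo-3-phenyl-8-(triisopropylsilyloxy)-1,2,3,4-tetrahydronaphthalen-4-yl]-2H-pyran-2-one
Product: 19 4-hydroxy-6-{4-hydroxy-2-phenyl-5-[(triisopropylsilyl)oxy]naphthalen-1-yl}-2H-pyran-2-one
Conditions: p-TsOH·H2O (10 mol %), toluene, 60 °C (run on about half of 18)
Reagents that add atoms: none
Why: Acid-catalysed dehydration with aromatization: ionization at tertiary benzylic C3, loss of a C2 proton to the enone and tautomerization through C4–H give the naphthol (rings E and F); the weakness of the tetralone is used here to make the second half, and both stereocentres are erased on purpose.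

Step 12
Reactants: 19 4-hydroxy-6-{4-hydroxy-2-phenyl-5-[(triisopropylsilyl)oxy]naphthalen-1-yl}-2H-pyran-2-one
Product: 20 3-[(dimethylamino)methyl]-4-hydroxy-6-{4-hydroxy-2-phenyl-5-[(triisopropylsilyl)oxy]naphthalen-1-yl}-2H-pyran-2-one
Conditions: Eschenmoser's salt (1.05 equiv), i-Pr2NEt (1.05 equiv), CH2Cl2, −20 to 0 °C
Reagents that add atoms: dimethylmethylideneammonium iodide (Eschenmoser's salt), C=[N+](C)C.[I-]
Why: Mannich reaction of a preformed iminium ion at C3'' of the pyrone, by far the most nucleophilic carbon (enol of a vinylogous acid); the only free naphthol ortho position is flanked by phenyl and should not compete at low temperature.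

Step 13
Reactants: 20 3-[(dimethylamino)methyl]-4-hydroxy-6-{4-hydroxy-2-phenyl-5-[(triisopropylsilyl)oxy]naphthalen-1-yl}-2H-pyran-2-one; 18 4-hydroxy-6-[(3R,4S)-3-hydroxy-1-oxo-3-phenyl-8-(triisopropylsilyloxy)-1,2,3,4-tetrahydronaphthalen-4-yl]-2H-pyran-2-one
Product: 22 O8,O5'''-bis(triisopropylsilyl) ether of wailupemycin H, via methide 21 (not isolated)
Conditions: AcOH (2 equiv), MeCN, 40 °C
Reagents that add atoms: none
Why: Elimination–addition of a Mannich base: loss of dimethylamine from 20 gives the 3-methylidenepyran-2,4-dione 21, and Michael addition of C3' of 18 forms the methylene bridge; 20 has no free C3''–H and 18 carries no electrophile, so only the mixed product should form, and AcOH buffers the amine so that the tetralone is not exposed to base.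

Step 14
Reactants: 22 O8,O5'''-bis(triisopropylsilyl) ether of wailupemycin H
Product: 23 wailupemycin H
Conditions: TBAF, AcOH (1:1, 2.5 equiv), THF, 0 °C
Reagents that add atoms: none
Why: Fluoride cleavage of the two aryl silyl ethers; buffering with AcOH should prevent phenoxide- or fluoride-induced retro-aldol cleavage, E1cB dehydration and retro-Michael opening of the bridge, so C3 and C4 are delivered as set in step 6.

**Compound list**

1 | 2-bromo-6-hydroxybenzaldehyde | O=Cc1c(O)cccc1Br | starting material
2 | 2-bromo-6-[(triisopropylsilyl)oxy]benzaldehyde | O=Cc1c(O[Si](C(C)C)(C(C)C)C(C)C)cccc1Br | intermediate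
3 | trimethyl[(1-phenylethenyl)oxy]silane | C=C(O[Si](C)(C)C)c1ccccc1 | starting material
4 | (3S)-3-{2-bromo-6-[(triisopropylsilyl)oxy]phenyl}-1-phenyl-3-[(trimethylsilyl)oxy]propan-1-one | O=C(c1ccccc1)C[C@H](O[Si](C)(C)C)c1c(O[Si](C(C)C)(C(C)C)C(C)C)cccc1Br | intermediate
5 | (3S)-3-{2-bromo-6-[(triisopropylsilyl)oxy]phenyl}-3-hydroxy-1-phenylpropan-1-one | O=C(c1ccccc1)C[C@H](O)c1c(O[Si](C(C)C)(C(C)C)C(C)C)cccc1Br | intermediate
6 | (3S)-3-{2-bromo-6-[(triisopropylsilyl)oxy]phenyl}-1-phenyl-3-[(triethylsilyl)oxy]propan-1-one | O=C(c1ccccc1)C[C@H](O[Si](CC)(CC)CC)c1c(O[Si](C(C)C)(C(C)C)C(C)C)cccc1Br | intermediate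
7 | (2-tert-butoxy-2-oxoethyl)zinc bromide | CC(C)(C)OC(=O)C[Zn]Br | starting material
8 | tert-butyl 2-{2-[(1S)-3-oxo-3-phenyl-1-[(triethylsilyl)oxy]propyl]-3-[(triisopropylsilyl)oxy]phenyl}acetate | O=C(c1ccccc1)C[C@H](O[Si](CC)(CC)CC)c1c(O[Si](C(C)C)(C(C)C)C(C)C)cccc1CC(=O)OC(C)(C)C | intermediate
9 | trimethylsilyl 2-{2-[(1S)-3-oxo-3-phenyl-1-[(triethylsilyl)oxy]propyl]-3-[(triisopropylsilyl)oxy]phenyl}acetate | O=C(c1ccccc1)C[C@H](O[Si](CC)(CC)CC)c1c(O[Si](C(C)C)(C(C)C)C(C)C)cccc1CC(=O)O[Si](C)(C)C | intermediate
10 | 2-{2-[(1S)-3-oxo-3-phenyl-1-[(triethylsilyl)oxy]propyl]-3-[(triisopropylsilyl)oxy]phenyl}acetic acid | O=C(c1ccccc1)C[C@H](O[Si](CC)(CC)CC)c1c(O[Si](C(C)C)(C(C)C)C(C)C)cccc1CC(=O)O | intermediate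
11 | mixed anhydride of 10 with p-toluenesulfonic acid | O=C(c1ccccc1)C[C@H](O[Si](CC)(CC)CC)c1c(O[Si](C(C)C)(C(C)C)C(C)C)cccc1CC(=O)OS(=O)(=O)c1ccc(C)cc1 | intermediate
12 | (1S,3R,4S)-3-hydroxy-3-phenyl-1-[(triethylsilyl)oxy]-8-[(triisopropylsilyl)oxy]-1,2,3,4-tetrahydronaphthalene-4-carboxylic acid 3,4-lactone (cis-fused β-lactone; O1, O3 and the acyl carbon on one face) | [C@H]1(O[Si](CC)(CC)CC)C[C@@]2(c3ccccc3)OC(=O)[C@H]2c2cccc(O[Si](C(C)C)(C(C)C)C(C)C)c12 | intermediate
13 | 2,2,6-trimethyl-4H-1,3-dioxin-4-one | CC1=CC(=O)OC(C)(C)O1 | starting material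
14 | 6-{2-oxo-2-[(1S,3R,4S)-3-hydroxy-3-phenyl-1-(triethylsilyloxy)-8-(triisopropylsilyloxy)-1,2,3,4-tetrahydronaphthalen-4-yl]ethyl}-2,2-dimethyl-4H-1,3-dioxin-4-one | [C@H]1(O[Si](CC)(CC)CC)C[C@](O)(c2ccccc2)[C@@H](C(=O)CC2=CC(=O)OC(C)(C)O2)c2cccc(O[Si](C(C)C)(C(C)C)C(C)C)c12 | intermediate
15 | 5-[(1S,3R,4S)-3-hydroxy-3-phenyl-1-(triethylsilyloxy)-8-(triisopropylsilyloxy)-1,2,3,4-tetrahydronaphthalen-4-yl]pent-1-ene-1,3,5-trione (acylketene) | [C@H]1(O[Si](CC)(CC)CC)C[C@](O)(c2ccccc2)[C@@H](C(=O)CC(=O)C=C=O)c2cccc(O[Si](C(C)C)(C(C)C)C(C)C)c12 | intermediate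
16 | 4-hydroxy-6-[(1S,3R,4S)-3-hydroxy-3-phenyl-1-(triethylsilyloxy)-8-(triisopropylsilyloxy)-1,2,3,4-tetrahydronaphthalen-4-yl]-2H-pyran-2-one | [C@H]1(O[Si](CC)(CC)CC)C[C@](O)(c2ccccc2)[C@@H](c2cc(O)cc(=O)o2)c2cccc(O[Si](C(C)C)(C(C)C)C(C)C)c12 | intermediate
17 | 4-hydroxy-6-[(1S,3R,4S)-1,3-dihydroxy-3-phenyl-8-(triisopropylsilyloxy)-1,2,3,4-tetrahydronaphthalen-4-yl]-2H-pyran-2-one | [C@H]1(O)C[C@](O)(c2ccccc2)[C@@H](c2cc(O)cc(=O)o2)c2cccc(O[Si](C(C)C)(C(C)C)C(C)C)c12 | intermediate
18 | 4-hydroxy-6-[(3R,4S)-3-hydroxy-1-oxo-3-phenyl-8-(triisopropylsilyloxy)-1,2,3,4-tetrahydronaphthalen-4-yl]-2H-pyran-2-one | O=C1C[C@](O)(c2ccccc2)[C@@H](c2cc(O)cc(=O)o2)c2cccc(O[Si](C(C)C)(C(C)C)C(C)C)c21 | intermediate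
19 | 4-hydroxy-6-{4-hydroxy-2-phenyl-5-[(triisopropylsilyl)oxy]naphthalen-1-yl}-2H-pyran-2-one | O=c1cc(O)cc(-c2c(-c3ccccc3)cc(O)c3c(O[Si](C(C)C)(C(C)C)C(C)C)cccc23)o1 | intermediate
20 | 3-[(dimethylamino)methyl]-4-hydroxy-6-{4-hydroxy-2-phenyl-5-[(triisopropylsilyl)oxy]naphthalen-1-yl}-2H-pyran-2-one | CN(C)Cc1c(O)cc(-c2c(-c3ccccc3)cc(O)c3c(O[Si](C(C)C)(C(C)C)C(C)C)cccc23)oc1=O | intermediate
21 | 6-{4-hydroxy-2-phenyl-5-[(triisopropylsilyl)oxy]naphthalen-1-yl}-3-methylidene-2H-pyran-2,4(3H)-dione | C=C1C(=O)C=C(-c2c(-c3ccccc3)cc(O)c3c(O[Si](C(C)C)(C(C)C)C(C)C)cccc23)OC1=O | intermediate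
22 | O8,O5'''-bis(triisopropylsilyl) ether of wailupemycin H (3R,4S) | O=C1C[C@](O)(c2ccccc2)[C@@H](c2cc(O)c(Cc3c(O)cc(-c4c(-c5ccccc5)cc(O)c5c(O[Si](C(C)C)(C(C)C)C(C)C)cccc45)oc3=O)c(=O)o2)c2cccc(O[Si](C(C)C)(C(C)C)C(C)C)c21 | intermediate
23 | wailupemycin H (3R,4S) | O=C1C[C@](O)(c2ccccc2)[C@@H](c2cc(O)c(Cc3c(O)cc(-c4c(-c5ccccc5)cc(O)c5c(O)cccc45)oc3=O)c(=O)o2)c2cccc(O)c21 | target

**Step count and risks**

Total step count: 14. Longest linear sequence: 14 steps (1 to 18, then 19, 20, 22, 23; 18 enters step 13 a second time as the other partner).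

Step 6 (key step). What may go wrong: insufficient facial discrimination if the conformational bias of the 1S silyloxy group and the catalyst do not reinforce each other as argued; oligomerization through the acyl ammonium or ketene stage because closure of a six-membered ring onto an aryl ketone is slow; loss of CO2 from the product by ionization of the tertiary benzylic C3–O bond. Fallback, from 8 back to 12: a substrate-controlled lithium aldol closure. Ester 8 is treated with LiN(SiMe3)2 in THF at −78 °C; the C4 ester enolate adds to the C3 ketone through a lithium-chelated chair that places oxygen and ester cis and is steered by the 1S centre. This should give tert-butyl (1S,3R,4S)-3-hydroxy-3-phenyl-1-(triethylsilyloxy)-8-(triisopropylsilyloxy)-1,2,3,4-tetrahydronaphthalene-4-carboxylate F1. TMSOTf/2,6-lutidine and buffer then give the corresponding hydroxy acid F2, and PhSO2Cl in pyridine at 0 °C lactonizes it by carboxyl activation to 12.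

Step 7. What may go wrong: proton transfer from C4 of the lactone to the dienolate in place of acyl transfer; after ring opening, retro-aldol cleavage of C3–C4 or epimerization at C4 during the quench. Fallback, from 12 back to 14: the lactone is first opened at the acyl carbon with MeNH(OMe)·HCl and i-PrMgCl at −20 °C to the N-methoxy-N-methyl amide F3, held as a magnesium chelate. F3 then acylates the lithium dienolate of 13, a well-tried acyl donor class for this enolate, to give 14.

Step 13. What may go wrong: retro-Michael opening of the new bridge with scrambling to the two symmetrical dimers; C-alkylation of the free naphthol ring by 21; amine-promoted dehydration of the tetralone of 18. Fallback, from 19 back to 22: an amine-free release of 21. Naphthyl pyrone 19 is condensed with paraformaldehyde and PhSH (EtOH, 60 °C) to the 3-[(phenylsulfanyl)methyl]pyrone F4, which m-CPBA at −40 °C oxidizes to the sulfoxide F5. F5 should lose benzenesulfenic acid at room temperature to give 21 in the presence of 18, which adds to it to give 22.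

Step 2. What may go wrong: low rate or poor facial selectivity with an aldehyde that carries two ortho substituents. Fallback, from 2 back to 5: Wittig reaction of 2 with Ph3P=CHC(O)Ph (toluene, 90 °C) gives the (E)-chalcone F6. Copper-catalysed enantioselective conjugate borylation (CuCl, NaOt-Bu, a Josiphos-type bisphosphine, B2pin2, MeOH, THF) gives the (3S)-boronate F7, and oxidation with NaBO3 with retention gives 5.

Step 10. What may go wrong: incomplete conversion of a carbinol that is flanked by the peri silyloxy group on the MnO2 surface; with stronger oxidants, attack at the electron-rich C3' of the pyrone enol. Fallback, from 17 back to 18: the acidic pyrone hydroxyl alone is silylated (TBSCl, Et3N, CH2Cl2, −40 °C) to the 4-silyloxy pyrone F8. The C1 carbinol is oxidized with Dess–Martin periodinane/NaHCO3 to the ketone F9, and the labile pyrone silyl ether is cleaved with AcOH/THF/H2O to give 18.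

**Further compounds**

F1 | step 6 | tert-butyl (1S,3R,4S)-3-hydroxy-3-phenyl-1-(triethylsilyloxy)-8-(triisopropylsilyloxy)-1,2,3,4-tetrahydronaphthalene-4-carboxylate | [C@H]1(O[Si](CC)(CC)CC)C[C@](O)(c2ccccc2)[C@@H](C(=O)OC(C)(C)C)c2cccc(O[Si](C(C)C)(C(C)C)C(C)C)c12
F2 | step 6 | (1S,3R,4S)-3-hydroxy-3-phenyl-1-(triethylsilyloxy)-8-(triisopropylsilyloxy)-1,2,3,4-tetrahydronaphthalene-4-carboxylic acid | [C@H]1(O[Si](CC)(CC)CC)C[C@](O)(c2ccccc2)[C@@H](C(=O)O)c2cccc(O[Si](C(C)C)(C(C)C)C(C)C)c12
F3 | step 7 | (1S,3R,4S)-3-hydroxy-N-methoxy-N-methyl-3-phenyl-1-(triethylsilyloxy)-8-(triisopropylsilyloxy)-1,2,3,4-tetrahydronaphthalene-4-carboxamide | [C@H]1(O[Si](CC)(CC)CC)C[C@](O)(c2ccccc2)[C@@H](C(=O)N(C)OC)c2cccc(O[Si](C(C)C)(C(C)C)C(C)C)c12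
F4 | step 13 | 4-hydroxy-6-{4-hydroxy-2-phenyl-5-[(triisopropylsilyl)oxy]naphthalen-1-yl}-3-[(phenylsulfanyl)methyl]-2H-pyran-2-one | O=c1oc(-c2c(-c3ccccc3)cc(O)c3c(O[Si](C(C)C)(C(C)C)C(C)C)cccc23)cc(O)c1CSc1ccccc1
F5 | step 13 | 4-hydroxy-6-{4-hydroxy-2-phenyl-5-[(triisopropylsilyl)oxy]naphthalen-1-yl}-3-[(phenylsulfinyl)methyl]-2H-pyran-2-one (both configurations at sulfur) | O=c1oc(-c2c(-c3ccccc3)cc(O)c3c(O[Si](C(C)C)(C(C)C)C(C)C)cccc23)cc(O)c1CS(=O)c1ccccc1
F6 | step 2 | (E)-3-{2-bromo-6-[(triisopropylsilyl)oxy]phenyl}-1-phenylprop-2-en-1-one | O=C(/C=C/c1c(O[Si](C(C)C)(C(C)C)C(C)C)cccc1Br)c1ccccc1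
F7 | step 2 | (3S)-3-{2-bromo-6-[(triisopropylsilyl)oxy]phenyl}-1-phenyl-3-(4,4,5,5-tetramethyl-1,3,2-dioxaborolan-2-yl)propan-1-one | O=C(c1ccccc1)C[C@H](B1OC(C)(C)C(C)(C)O1)c1c(O[Si](C(C)C)(C(C)C)C(C)C)cccc1Br
F8 | step 10 | 4-[(tert-butyldimethylsilyl)oxy]-6-[(1S,3R,4S)-1,3-dihydroxy-3-phenyl-8-(triisopropylsilyloxy)-1,2,3,4-tetrahydronaphthalen-4-yl]-2H-pyran-2-one | [C@H]1(O)C[C@](O)(c2ccccc2)[C@@H](c2cc(O[Si](C)(C)C(C)(C)C)cc(=O)o2)c2cccc(O[Si](C(C)C)(C(C)C)C(C)C)c12
F9 | step 10 | 4-[(tert-butyldimethylsilyl)oxy]-6-[(3R,4S)-3-hydroxy-1-oxo-3-phenyl-8-(triisopropylsilyloxy)-1,2,3,4-tetrahydronaphthalen-4-yl]-2H-pyran-2-one | O=C1C[C@](O)(c2ccccc2)[C@@H](c2cc(O[Si](C)(C)C(C)(C)C)cc(=O)o2)c2cccc(O[Si](C(C)C)(C(C)C)C(C)C)c21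
A1 | alternative 1 | 6-[1-(2-acetyl-3-hydroxyphenyl)-2-oxo-2-phenylethyl]-4-hydroxy-2H-pyran-2-one (configurationally labile at the methine) | CC(=O)c1c(O)cccc1C(C(=O)c1ccccc1)c1cc(O)cc(=O)o1
A2 | alternative 1 | 4-hydroxy-6-[(3R,4S)-3,8-dihydroxy-1-oxo-3-phenyl-1,2,3,4-tetrahydronaphthalen-4-yl]-2H-pyran-2-one | O=C1C[C@](O)(c2ccccc2)[C@@H](c2cc(O)cc(=O)o2)c2cccc(O)c21
A3 | alternative 1 | 6-(4,5-dihydroxy-2-phenylnaphthalen-1-yl)-4-hydroxy-2H-pyran-2-one | O=c1cc(O)cc(-c2c(-c3ccccc3)cc(O)c3c(O)cccc23)o1
A4 | alternative 2 | 3,3'-methylenebis{4-hydroxy-6-[(3R,4S)-3,8-dihydroxy-1-oxo-3-phenyl-1,2,3,4-tetrahydronaphthalen-4-yl]-2H-pyran-2-one} | O=C1C[C@](O)(c2ccccc2)[C@@H](c2cc(O)c(Cc3c(O)cc([C@H]4c5cccc(O)c5C(=O)C[C@]4(O)c4ccccc4)oc3=O)c(=O)o2)c2cccc(O)c21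
A5 | alternative 3 | 2-[(4-methoxy-2-oxo-2H-pyran-6-yl)methyl]-6-[(triisopropylsilyl)oxy]benzaldehyde | O=Cc1c(O[Si](C(C)C)(C(C)C)C(C)C)cccc1Cc1cc(OC)cc(=O)o1
A6 | alternative 3 | methyl 1-hydroxy-4-(4-methoxy-2-oxo-2H-pyran-6-yl)-2-phenyl-8-[(triisopropylsilyl)oxy]-1,2,3,4-tetrahydronaphthalene-2-carboxylate (configuration not specified) | COC(=O)C1(c2ccccc2)CC(c2cc(OC)cc(=O)o2)c2cccc(O[Si](C(C)C)(C(C)C)C(C)C)c2C1O
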